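Beside this flask stands a neighbour charged with 3.0 M of Zo in place of 1.20 M, and one rate reads both.

    Aj ⇌ Lx, rate k1*(cs1 - [Lx]) while solid is left; crystals form when [Lx] > cs1 (cs1 = 0.33 M, k1 = 0.40 h⁻¹)
    Lx + Zo → Dz (k2 = 0.15 L mol⁻¹ h⁻¹)
    Lx + Dz → Qo (k3 = 0.063 L mol⁻¹ h⁻¹)
    Zo ⇌ Ym (K4 = 2.1, k4 = 0.16 h⁻¹)
    Aj + Dz → Xo (k5 = 0.13 L mol⁻¹ h⁻¹)

Aj 1.0 M; Zo 1.20 M; time 3.0 h

- in percentages every species weighs as the Aj in it: one Qo or Xo counts as two
- as a solid, counted per litre of solution: Aj
- at the start none of Aj is in solution
- Lx means what is dissolved; the solid is not counted in it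
- run time (flask): 3.0 h

1. amount of Dz at 3.0 h, in percent of the Aj charged
2. concentration of Lx in solution at 3.0 h, in percent of saturation

My own reckoning starts with the solid. At full pace, dissolution brings 0.396 M by the asked time, less than the charge, so solid stands throughout in this flask. c_Lx starts at zero and rises with the slope

k1·cs1 = 0.132 M h⁻¹.

Two terms bend that slope. Dissolution slows as c_Lx rises, and Zo removes Lx, a pseudo-first-order loss while Zo is held at its charge:

λ = 0.40 h⁻¹ + 0.180 h⁻¹ = 0.580 h⁻¹.

This sum is the filling rate of Lx: the dissolution coefficient plus the rate constant of Lx + Zo times c_Zo. The dissolution term is the larger. The curve runs into the level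

c_Lx = slope/λ = 0.228 M,

and its knee lies at

1/λ = 1.72 h,

where the starting tangent meets that level. Joined, c_Lx = level·(1 − e^(−λt)), which at 3.0 h gives 56.9% of saturation.

Dz starts flat and turns at the same knee into a straight rise of

k2·c_Zo·level = 0.0410 M h⁻¹.

Its area gives

c_Dz = slope·(t − (1 − e^(−λt))/λ),

or 6.47% of the charge. This figure holds Zo at its charge and counts no loss of Dz.

The forecast gives 3.5% of Dz and 62% of saturation, holding that “Lx climbs slowly to about 0.2 M”.

The simulation gives 4.33% of Dz, below my figure, and 60.1% of saturation.

In this flask the same curve gives 40.1% of saturation at 1.50 h, and the run reads 40.8%. In the neighbour with more Zo, λ becomes 0.850 h⁻¹, so c_Lx at 3.0 h reckons to 14.3% of the Aj charged, and that flask holds 16.2%. Of the effects tried on Dz in this flask, the largest single one is that of the low solubility of Lx, which also sets how fast it dissolves. Removing that limit lifts Dz from 4.33% to 27.8%, a quarter of what is missing.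

(The numbers come from no measurement; the rest is arithmetic.)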